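**Plan**

Ring labels: A has its OH para to the biaryl bond, B has its OH next to the diaryl ether oxygen, C is the para-phenylene, D has its OH ortho to the biaryl bond.
Cuts: the phenols are masked (A and B as OMe, D as OMs) and the A-B bridge carbon on ring B is raised to C=O. The macrocycle is then opened at the C(=O)-ring B bond, and the seco acid is cut at the A-D biaryl bond, at the C-D bridge (as C=C) and at the ring C carbon-oxygen bond of the ether.
Forward order: B-C ether (SNAr), C-D stilbene (Wittig), A-D biaryl (Suzuki-Miyaura), one hydrogenation to the seco arylacetic acid, Friedel-Crafts closure of the only new ring (16-membered), then C=O to CH2 and unmasking.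
Enabling feature: the ring B carbon that bears the A-B bridge is the C-H para to the ring B oxygen, the most nucleophilic position of the seco acid. In ring D both carbons ortho to the biaryl bond are substituted (O and CH2), so the ring A arylacetyl cation has no six-membered phenanthrol outlet, and the OMs group also disarms the ipso carbon, the oxygen and the para C-H of ring D.
Stereochemistry: the target has no stereocentre and no C=C, and the stilbene E/Z mixture is erased by hydrogenation, so nothing has to be controlled.

Key step: step 11

Assumption: the biaryl axis is undefined in the target structure, so all macrocycles are taken as racemic or interconverting and are drawn without axial descriptors.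

**Route**

Step 1
Reactants: 1 guaiacol; 2 4-fluorobenzaldehyde
Product: 3 4-(2-methoxyphenoxy)benzaldehyde
Conditions: K2CO3, DMF, 150 °C
Reagents that add atoms: none
Why: Nucleophilic aromatic substitution (SNAr), in which the para formyl group activates the C-F bond towards the guaiacolate, a standard entry to 4-aryloxybenzaldehydes.

Step 2
Reactants: 3 4-(2-methoxyphenoxy)benzaldehyde
Product: 4 [4-(2-methoxyphenoxy)phenyl]methanol
Conditions: NaBH4, MeOH, 0 °C to rt
Reagents that add atoms: none
Why: Borohydride reduction of an aromatic aldehyde, which leaves both ether groups untouched.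

Step 3
Reactants: 4 [4-(2-methoxyphenoxy)phenyl]methanol
Product: 5 [4-(2-methoxyphenoxy)benzyl]triphenylphosphonium bromide
Conditions: PPh3·HBr, MeCN, reflux
Reagents that add atoms: triphenylphosphine hydrobromide, Br.c1ccc(cc1)P(c1ccccc1)c1ccccc1
Why: Direct phosphonium salt formation from an electron-rich benzylic alcohol, in which HBr activates the para-aryloxybenzylic C-O bond and PPh3 is alkylated at phosphorus, so no separate halide step is needed.

Step 4
Reactants: 6 2-bromo-3-hydroxybenzaldehyde
Product: 7 2-bromo-3-formylphenyl methanesulfonate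
Conditions: MsCl, Et3N, CH2Cl2, 0 °C
Reagents that add atoms: methanesulfonyl chloride, CS(=O)(=O)Cl
Why: O-Sulfonylation of a phenol; the mesylate is chosen because it withdraws electron density from ring D for step 11 and tolerates mild base, palladium catalysis, neutral hydrogenation and acid.

Step 5
Reactants: 5 [4-(2-methoxyphenoxy)benzyl]triphenylphosphonium bromide; 7 2-bromo-3-formylphenyl methanesulfonate
Product: 9 2-bromo-3-{2-[4-(2-methoxyphenoxy)phenyl]ethenyl}phenyl methanesulfonate (E/Z mixture), via benzylidene phosphorane 8 (not isolated)
Conditions: K2CO3, 18-crown-6 (cat.), CH2Cl2, reflux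
Reagents that add atoms: none
Why: Wittig olefination under solid-liquid phase-transfer conditions, where carbonate is basic enough for the benzylic salt but too weak to harm the mesylate, and the alkene geometry does not matter because step 10 saturates it.

Step 6
Reactants: 10 3-methoxyphenylacetic acid
Product: 11 2-(2-bromo-5-methoxyphenyl)acetic acid
Conditions: NBS, MeCN, 0 °C to rt
Reagents that add atoms: N-bromosuccinimide, O=C1CCC(=O)N1Br
Why: Electrophilic aromatic bromination, which in MeCN goes para to methoxy and thus ortho to the CH2CO2H group, setting the ring A pattern (oxygen para and side chain ortho to the future biaryl bond).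

Step 7
Reactants: 11 2-(2-bromo-5-methoxyphenyl)acetic acid
Product: 12 benzyl 2-(2-bromo-5-methoxyphenyl)acetate
Conditions: BnBr, K2CO3, DMF, rt
Reagents that add atoms: benzyl bromide, BrCc1ccccc1
Why: SN2 O-alkylation of the carboxylate; the benzyl ester lets the acid be released later by hydrogenolysis, so the mesylate never meets hydroxide before step 13.

Step 8
Reactants: 12 benzyl 2-(2-bromo-5-methoxyphenyl)acetate
Product: 13 benzyl 2-[5-methoxy-2-(4,4,5,5-tetramethyl-1,3,2-dioxaborolan-2-yl)phenyl]acetate
Conditions: B2pin2, Pd(dppf)Cl2 (cat.), KOAc, 1,4-dioxane, 90 °C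
Reagents that add atoms: bis(pinacolato)diboron, CC1(C)OB(OC1(C)C)B1OC(C)(C)C(C)(C)O1
Why: Miyaura borylation of an aryl bromide, in which acetate is too weak a base to enolise the arylacetate or to start homocoupling.

Step 9
Reactants: 9 2-bromo-3-{2-[4-(2-methoxyphenoxy)phenyl]ethenyl}phenyl methanesulfonate (E/Z mixture); 13 benzyl 2-[5-methoxy-2-(4,4,5,5-tetramethyl-1,3,2-dioxaborolan-2-yl)phenyl]acetate
Product: 14 benzyl 2-(4-methoxy-2'-{2-[4-(2-methoxyphenoxy)phenyl]ethenyl}-6'-(methylsulfonyloxy)biphenyl-2-yl)acetate (E/Z mixture)
Conditions: Pd(OAc)2 (cat.), SPhos, K3PO4, toluene/H2O (20:1), 90 °C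
Reagents that add atoms: none
Why: Suzuki-Miyaura coupling with a bulky electron-rich biarylphosphine suited to tri-ortho-substituted biaryls, in which the C-Br bond adds to zerovalent palladium far faster than the C-OMs bond and phosphate is too weak for ester alpha-arylation.

Step 10
Reactants: 14 benzyl 2-(4-methoxy-2'-{2-[4-(2-methoxyphenoxy)phenyl]ethenyl}-6'-(methylsulfonyloxy)biphenyl-2-yl)acetate (E/Z mixture)
Product: 15 seco acid, 2-(4-methoxy-2'-{2-[4-(2-methoxyphenoxy)phenyl]ethyl}-6'-(methylsulfonyloxy)biphenyl-2-yl)acetic acid
Conditions: H2 (1-3 bar), Pd/C, EtOAc/EtOH, rt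
Reagents that add atoms: none
Why: Heterogeneous catalytic hydrogenation saturates both stilbene isomers and hydrogenolyses the benzyl ester in one neutral operation, to which aryl mesylates, aryl methyl ethers and the diaryl ether are inert.

Step 11
Reactants: 15 seco acid, 2-(4-methoxy-2'-{2-[4-(2-methoxyphenoxy)phenyl]ethyl}-6'-(methylsulfonyloxy)biphenyl-2-yl)acetic acid
Product: 17 macrocyclic deoxybenzoin ketone (16-membered ring A-CH2-C(=O)-B-O-C-CH2CH2-D-A; OMe on A para to the biaryl bond, OMe on B para to the C=O, OMs on D ortho to the biaryl bond), via seco acid chloride 16 (not isolated)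
Conditions: (COCl)2, DMF (cat.), CH2Cl2, 0 °C to rt, evaporate; then 16 in CH2Cl2 added by syringe pump over 12 h to SnCl4 (5 equiv), CH2Cl2, 0 °C to rt (final about 1 mM); 1 M HCl work-up
Reagents that add atoms: oxalyl chloride, O=C(Cl)C(=O)Cl (gives the chlorine of 16; no atom of it remains in 17)
Why: Oxalyl chloride converts 15 into 16, SnCl4 ionises 16 to an arylacetyl acylium ion, this bonds to the ring B C-H carbon para to methoxy to give an oxygen-stabilised arenium ion, and proton loss gives 17. The closest known reaction type is the high-dilution intramolecular Friedel-Crafts acylation of aryl-terminated acid chlorides to cyclophane ketones. The one ring formed is 16-membered and arises by head-to-tail closure (16-exo-dig at the acylium carbon, ring B ending up meta-bridged between the new carbonyl and the ether oxygen), while slow addition keeps free 16 so dilute that dimerisation should stay behind. Site selectivity within ring B is needed and comes from methoxy being a stronger para director than the aryloxy oxygen, whose lone pair is shared with ring C. Selectivity among the rings comes from the substrate: ring D has no free ortho carbon and is electron-poor through OMs (no phenanthrol, no ipso spirocyclisation, no acyl transfer to oxygen, no intermolecular attack para to oxygen), ring A offers only crowded positions ortho to methoxy, and ring C could react only through a strained 10- or 11-membered ring. No stereocentre is created, and the new carbonyl group makes ring B too electron-poor for a second acylation.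

Step 12
Reactants: 17 macrocyclic deoxybenzoin ketone
Product: 18 ring A, ring B di-O-methyl ether, ring D O-mesylate of the target (both bridges CH2CH2)
Conditions: Et3SiH, CF3CO2H, CH2Cl2, rt to 40 °C
Reagents that add atoms: none
Why: Ionic hydrogenation, in which the protonated para-methoxyaryl ketone takes hydride from the silane, the carbinol ionises to a methoxy-stabilised benzylic cation that takes a second hydride, and mesylate and methyl ethers are acid-stable.

Step 13
Reactants: 18 ring A, ring B di-O-methyl ether, ring D O-mesylate of the target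
Product: 19 ring A, ring B di-O-methyl ether of the target (ring D phenol free)
Conditions: 2 M aq NaOH, 1,4-dioxane, 80 °C; then 1 M HCl
Reagents that add atoms: none
Why: Alkaline hydrolysis of an aryl sulfonate with S-O cleavage (attack at sulfur or E1cB through sulfene) frees the ring D phenol, while aryl methyl ethers and the diaryl ether are inert to hydroxide.

Step 14
Reactants: 19 ring A, ring B di-O-methyl ether of the target
Product: 20 target
Conditions: BBr3, CH2Cl2, -78 °C to rt; H2O
Reagents that add atoms: none
Why: Lewis-acid ether cleavage, in which BBr3 binds each methoxy oxygen and bromide removes the methyl group by SN2, while the diaryl ether has no sp3 C-O bond and survives.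

**Compound list**

1 | guaiacol | COc1ccccc1O | starting material
2 | 4-fluorobenzaldehyde | O=Cc1ccc(F)cc1 | starting material
3 | 4-(2-methoxyphenoxy)benzaldehyde | COc1ccccc1Oc1ccc(C=O)cc1 | intermediate
4 | [4-(2-methoxyphenoxy)phenyl]methanol | COc1ccccc1Oc1ccc(CO)cc1 | intermediate
5 | [4-(2-methoxyphenoxy)benzyl]triphenylphosphonium bromide | COc1ccccc1Oc1ccc(cc1)C[P+](c1ccccc1)(c1ccccc1)c1ccccc1.[Br-] | intermediate
6 | 2-bromo-3-hydroxybenzaldehyde | O=Cc1cccc(O)c1Br | starting material
7 | 2-bromo-3-formylphenyl methanesulfonate | CS(=O)(=O)Oc1cccc(C=O)c1Br | intermediate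
8 | [4-(2-methoxyphenoxy)benzylidene]triphenylphosphorane (not isolated) | COc1ccccc1Oc1ccc(cc1)C=P(c1ccccc1)(c1ccccc1)c1ccccc1 | intermediate
9 | 2-bromo-3-{2-[4-(2-methoxyphenoxy)phenyl]ethenyl}phenyl methanesulfonate (E/Z mixture, geometry left open) | COc1ccccc1Oc1ccc(cc1)C=Cc1cccc(OS(C)(=O)=O)c1Br | intermediate
10 | 3-methoxyphenylacetic acid | COc1cccc(CC(=O)O)c1 | starting material
11 | 2-(2-bromo-5-methoxyphenyl)acetic acid | COc1ccc(Br)c(CC(=O)O)c1 | intermediate
12 | benzyl 2-(2-bromo-5-methoxyphenyl)acetate | COc1ccc(Br)c(CC(=O)OCc2ccccc2)c1 | intermediate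
13 | benzyl 2-[5-methoxy-2-(4,4,5,5-tetramethyl-1,3,2-dioxaborolan-2-yl)phenyl]acetate | COc1ccc(B2OC(C)(C)C(C)(C)O2)c(CC(=O)OCc2ccccc2)c1 | intermediate
14 | benzyl 2-(4-methoxy-2'-{2-[4-(2-methoxyphenoxy)phenyl]ethenyl}-6'-(methylsulfonyloxy)biphenyl-2-yl)acetate (E/Z mixture, geometry left open) | COc1ccc(c(c1)CC(=O)OCc1ccccc1)-c1c(OS(C)(=O)=O)cccc1C=Cc1ccc(cc1)Oc1ccccc1OC | intermediate
15 | seco acid, 2-(4-methoxy-2'-{2-[4-(2-methoxyphenoxy)phenyl]ethyl}-6'-(methylsulfonyloxy)biphenyl-2-yl)acetic acid | COc1ccc(c(c1)CC(=O)O)-c1c(OS(C)(=O)=O)cccc1CCc1ccc(cc1)Oc1ccccc1OC | intermediate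
16 | seco acid chloride, the acetyl chloride of 15 (not isolated) | COc1ccc(c(c1)CC(=O)Cl)-c1c(OS(C)(=O)=O)cccc1CCc1ccc(cc1)Oc1ccccc1OC | intermediate
17 | macrocyclic deoxybenzoin ketone (C=O on ring B para to OMe) | COc1ccc2c(c1)CC(=O)c1ccc(OC)c(c1)Oc1ccc(cc1)CCc1cccc(OS(C)(=O)=O)c1-2 | intermediate
18 | ring A, ring B di-O-methyl ether, ring D O-mesylate of the target | COc1ccc2c(c1)CCc1ccc(OC)c(c1)Oc1ccc(cc1)CCc1cccc(OS(C)(=O)=O)c1-2 | intermediate
19 | ring A, ring B di-O-methyl ether of the target | COc1ccc2c(c1)CCc1ccc(OC)c(c1)Oc1ccc(cc1)CCc1cccc(O)c1-2 | intermediate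
20 | target | Oc1ccc2c(c1)CCc1ccc(O)c(c1)Oc1ccc(cc1)CCc1cccc(O)c1-2 | target

**Step count**

Total step count: 14.
Longest linear sequence: 10 steps (1, 2, 3, 5, 9, 10, 11, 12, 13, 14).

**Steps most likely to fail**

Step 11. Three processes are at risk here:
- intermolecular acylation overtaking the slow 16-membered closure
- attack on ring B para to the aryloxy oxygen rather than para to methoxy
- loss of CO from the acylium ion before it reaches ring B

The fallback sets out from 15 and comes back at 18. It forms the same C-C bond with reversed polarity, at a ring B carbon fixed beforehand by a halogen. Iodination of 15 (N-iodosuccinimide, catalytic CF3CO2H, MeCN) is an intermolecular substitution free of ring strain. It should pick the position para to the ring B methoxy group, because ring D is deactivated and rings A and C have no free para position, and so give the iodo seco acid F1. BH3·THF reduces it to the iodo arylethanol F2, and Dess-Martin periodinane in CH2Cl2 gives the iodo arylacetaldehyde F3. Nozaki-Hiyama-Kishi ring closure (CrCl2 in excess, catalytic NiCl2, DMF, high dilution, rt) adds the ring B carbon to the aldehyde and gives the macrocyclic benzylic alcohol F4. Its carbinol configuration is not controlled and does not matter. Et3SiH and CF3CO2H then remove the hydroxyl group and deliver 18.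

Step 9. The arylpalladium intermediate is slowed by its two ortho groups. It may be diverted into C-H activation of ring C across the Z-stilbene or into Heck-type addition to the alkene, while the boronate undergoes protodeboronation as it waits.

The fallback sets out from 7 and comes back at 14. It makes the biaryl before ring C is attached and reverses the polarity of the olefination. NaBH4 in MeOH at 0 °C reduces 7 to 2-bromo-3-(hydroxymethyl)phenyl methanesulfonate F5. This small bromide offers palladium neither an alkene nor a ring C C-H bond. It is coupled with 13 under the conditions of step 9 to give the biaryl benzylic alcohol F6. PPh3·HBr in refluxing MeCN converts F6 into the biaryl phosphonium bromide F7. K2CO3 and 18-crown-6 in CH2Cl2 generate the biaryl ylide F8, which olefinates aldehyde 3 to give 14. Compounds 4, 5, 8 and 9 are then no longer needed.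

Step 12. The reduction may stall at the carbinol or trifluoroacetate stage, or the benzylic cation may be captured transannularly by a neighbouring arene of the macrocycle.

The fallback sets out from 17 and comes back at 19. It replaces the cationic pathway by an anionic one. In a Wolff-Kishner reduction (N2H4·H2O, KOH, diethylene glycol, 130 °C then 200 °C; acidic work-up) hydroxide strips the mesylate and the ketone condenses to the macrocyclic hydrazone F9. Base-induced loss of nitrogen leaves the CH2 group, so 19 is reached directly and step 13 falls away. Any methyl ether cleaved at this temperature does no harm, because step 14 removes all of them.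

**Further compounds**

F1 | step 11 | iodo seco acid, 15 with iodine on ring B para to OMe | COc1ccc(c(c1)CC(=O)O)-c1c(OS(C)(=O)=O)cccc1CCc1ccc(cc1)Oc1cc(I)ccc1OC
F2 | step 11 | iodo arylethanol, CH2CH2OH in place of CH2CO2H | COc1ccc(c(c1)CCO)-c1c(OS(C)(=O)=O)cccc1CCc1ccc(cc1)Oc1cc(I)ccc1OC
F3 | step 11 | iodo arylacetaldehyde | COc1ccc(c(c1)CC=O)-c1c(OS(C)(=O)=O)cccc1CCc1ccc(cc1)Oc1cc(I)ccc1OC
F4 | step 11 | macrocyclic benzylic alcohol (carbinol configuration not controlled) | COc1ccc2c(c1)CC(O)c1ccc(OC)c(c1)Oc1ccc(cc1)CCc1cccc(OS(C)(=O)=O)c1-2
F5 | step 9 | 2-bromo-3-(hydroxymethyl)phenyl methanesulfonate | CS(=O)(=O)Oc1cccc(CO)c1Br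
F6 | step 9 | biaryl benzylic alcohol, benzyl 2-[2'-(hydroxymethyl)-4-methoxy-6'-(methylsulfonyloxy)biphenyl-2-yl]acetate | COc1ccc(c(c1)CC(=O)OCc1ccccc1)-c1c(OS(C)(=O)=O)cccc1CO
F7 | step 9 | biaryl phosphonium bromide | COc1ccc(c(c1)CC(=O)OCc1ccccc1)-c1c(OS(C)(=O)=O)cccc1C[P+](c1ccccc1)(c1ccccc1)c1ccccc1.[Br-]
F8 | step 9 | biaryl ylide | COc1ccc(c(c1)CC(=O)OCc1ccccc1)-c1c(OS(C)(=O)=O)cccc1C=P(c1ccccc1)(c1ccccc1)c1ccccc1
F9 | step 12 | macrocyclic hydrazone (ring D phenol free, C=N geometry left open) | COc1ccc2c(c1)CC(=NN)c1ccc(OC)c(c1)Oc1ccc(cc1)CCc1cccc(O)c1-2
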